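**Plan**

- Numbering: naphthalene C1 carries ring C (3,4-dimethoxyphenyl), C2 OH, C3 CHO, C7 OH, C8 OMe; ring A = C4a/C5–C8/C8a, ring B = C1–C4/C4a/C8a.
- Retrosynthesis: CHO goes back to CO2Me and C7–OH to OBn. Ring B is then cut at C2–C3 (retro-6π of a ketene onto an acrylate) and at C1–C1′ (retro-Wolff, ring C returned to the future C2), leaving an α-diazo deoxybenzoin. That is cut at C1–C8a (ketone α-arylation of an aryl triflate) and at C3=C4 (olefination of an aldehyde).
- Enabling feature: C1 of ring B lies between C2 and the peri-crowded C8a, so ring C can reach C1 by a 1,2-shift from the carbon that becomes C2 instead of by a hindered coupling. The C2(OH)–C3(C=O) bond maps onto a ketene carbon meeting an acrylate α-carbon.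
- Forward: ring A comes from 2-methoxyresorcinol (formyl, benzyl, triflate). The acrylate and then ring C (as acetoveratrone) are attached, diazo transfer sets up step 7, and ring B closes there. Ester-to-aldehyde adjustment and debenzylation finish the route.
- Stereochemistry: the target has no stereocentre. The only stereo element on the way is the E-alkene from the olefination, which is absorbed into ring B.

Key step: step 7

Remark: the C1–C1′ axis has no ortho substituent on ring C and is taken to rotate freely, so the target is treated as achiral.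

**Route**

Step 1
Reactants: 1 2-methoxybenzene-1,3-diol
Product: 3 2,4-dihydroxy-3-methoxybenzaldehyde, via iminium chloride 2 (not isolated)
Conditions: POCl3, DMF, MeCN, 0 °C to rt; then H2O, 50 °C
Reagents that add atoms: N,N-dimethylformamide, CN(C)C=O; water, O
Why: Vilsmeier–Haack formylation of a resorcinol, in which the two positions ortho/para to the hydroxyls are equivalent by symmetry, the remaining position is only meta to both hydroxyls, and the first iminium group deactivates the ring toward a second attack.

Step 2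
Reactants: 3 2,4-dihydroxy-3-methoxybenzaldehyde
Product: 4 4-(benzyloxy)-2-hydroxy-3-methoxybenzaldehyde
Conditions: BnBr, NaHCO3, KI (cat.), MeCN, 80 °C
Reagents that add atoms: benzyl bromide, BrCc1ccccc1
Why: Williamson etherification with a weak base should alkylate only the 4-OH (para to the aldehyde, more acidic), because the 2-OH is held in a hydrogen bond to the carbonyl group.

Step 3
Reactants: 4 4-(benzyloxy)-2-hydroxy-3-methoxybenzaldehyde
Product: 5 3-(benzyloxy)-6-formyl-2-methoxyphenyl trifluoromethanesulfonate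
Conditions: Tf2O, pyridine, CH2Cl2, 0 °C
Reagents that add atoms: trifluoromethanesulfonic anhydride, O=S(=O)(OS(=O)(=O)C(F)(F)F)C(F)(F)F
Why: O-triflation of the remaining phenol turns the C–O bond at the future C8a into a cross-coupling handle, and the aldehyde and both ethers are inert to the reagent.

Step 4
Reactants: 5 3-(benzyloxy)-6-formyl-2-methoxyphenyl trifluoromethanesulfonate, 6 trimethyl phosphonoacetate
Product: 7 methyl (E)-3-[4-(benzyloxy)-3-methoxy-2-{[(trifluoromethyl)sulfonyl]oxy}phenyl]prop-2-enoate
Conditions: LiCl, DBU, MeCN, rt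
Reagents that add atoms: none
Why: Horner–Wadsworth–Emmons olefination of an aromatic aldehyde with a stabilised phosphonate should give the E-enoate, and the mild LiCl/amine base leaves the aryl triflate untouched.

Step 5
Reactants: 7 methyl (E)-3-[4-(benzyloxy)-3-methoxy-2-{[(trifluoromethyl)sulfonyl]oxy}phenyl]prop-2-enoate, 8 1-(3,4-dimethoxyphenyl)ethanone
Product: 9 methyl (E)-3-{4-(benzyloxy)-2-[2-(3,4-dimethoxyphenyl)-2-oxoethyl]-3-methoxyphenyl}prop-2-enoate
Conditions: Pd(OAc)2 (5 mol %), XPhos (10 mol %), K3PO4, PhMe, 90 °C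
Reagents that add atoms: none
Why: Palladium-catalysed α-arylation of a methyl ketone enolate (Buchwald–Hartwig type), in which the bulky biaryl phosphine supports oxidative addition and reductive elimination at the doubly ortho-substituted triflate, the weak base spares triflate, ester and cinnamate, and the hindered product should not be arylated twice.

Step 6
Reactants: 9 methyl (E)-3-{4-(benzyloxy)-2-[2-(3,4-dimethoxyphenyl)-2-oxoethyl]-3-methoxyphenyl}prop-2-enoate
Product: 10 methyl (E)-3-{4-(benzyloxy)-2-[1-diazo-2-(3,4-dimethoxyphenyl)-2-oxoethyl]-3-methoxyphenyl}prop-2-enoate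
Conditions: 4-acetamidobenzenesulfonyl azide, DBU, MeCN, 0 °C, dark; used at once
Reagents that add atoms: 4-acetamidobenzenesulfonyl azide, CC(=O)Nc1ccc(cc1)S(=O)(=O)N=[N+]=[N-]
Why: Regitz diazo transfer to the methylene activated by both an aryl and an aroyl group, whose DBU enolate attacks the sulfonyl azide and expels the sulfonamide; cold, dark handling keeps the diazo group from adding to the acrylate.

Step 7
Reactants: 10 methyl (E)-3-{4-(benzyloxy)-2-[1-diazo-2-(3,4-dimethoxyphenyl)-2-oxoethyl]-3-methoxyphenyl}prop-2-enoate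
Product: 13 methyl 6-(benzyloxy)-4-(3,4-dimethoxyphenyl)-3-hydroxy-5-methoxynaphthalene-2-carboxylate, via diarylketene 11 (not isolated), via keto tautomer 12 (not isolated)
Conditions: hν (450 nm LEDs), PhMe (0.01 M, degassed, dry), 10 °C; then 80 °C, dark
Reagents that add atoms: none
Why: Visible-light excitation of the α-diazo ketone expels N2 and the 3,4-dimethoxyphenyl group shifts from the acyl carbon to the diazo carbon (Wolff rearrangement, as in the classical conversion of 2-diazo-1,2-diarylethanones into diarylketenes), which forms C1–C1′ and makes the former carbonyl carbon the ketene carbon C2 of 11. In 11 the bonds C2=C1, C8a=C4a and C4=C3 form a cis-locked triene, which on warming should close by a thermal disrotatory 6π-electrocyclisation (C2–C3 bond, six-membered carbocyclic ring B, as in the last stage of dienylketene benzannulations) to the ortho-quinoid keto tautomer 12. The doubly activated C3–H of 12 then moves to oxygen, which restores the aromaticity of ring A and gives the 2-naphthol. No stereocentre remains: C3 of 12 is a transient racemic sp3 centre that the enolisation flattens, and the E-geometry of the acrylate serves only to turn the ester outward in the ring closure. The step needs rearrangement to outrun dipolar addition or 1,7-cyclisation of the diazo group onto the acrylate and carbene insertion into the ortho-methoxy group. This is secured by the acyl stabilisation of the diazo group, by 450 nm light that excites only the diazo ketone chromophore at low temperature (no E/Z scrambling of the cinnamate), by the high migratory aptitude of the electron-rich aryl group, and by dry, dilute toluene so that the ketene meets no nucleophile before it cyclises.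

Step 8
Reactants: 13 methyl 6-(benzyloxy)-4-(3,4-dimethoxyphenyl)-3-hydroxy-5-methoxynaphthalene-2-carboxylate
Product: 14 7-(benzyloxy)-1-(3,4-dimethoxyphenyl)-3-(hydroxymethyl)-8-methoxynaphthalen-2-ol
Conditions: LiAlH4 (excess), THF, 0 °C to rt; Rochelle-salt work-up
Reagents that add atoms: none
Why: Hydride reduction of the ester with LiAlH4, where the first equivalent only deprotonates the naphthol and the benzyl and methyl ethers are inert, as in the standard reduction of 3-hydroxy-2-naphthoates.

Step 9
Reactants: 14 7-(benzyloxy)-1-(3,4-dimethoxyphenyl)-3-(hydroxymethyl)-8-methoxynaphthalen-2-ol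
Product: 15 6-(benzyloxy)-4-(3,4-dimethoxyphenyl)-3-hydroxy-5-methoxynaphthalene-2-carbaldehyde
Conditions: MnO2 (activated), CH2Cl2, rt
Reagents that add atoms: none
Why: MnO2 oxidation is selective for the benzylic alcohol and should stop at the aldehyde, which is stabilised by the hydrogen bond to the neighbouring naphthol; the C1-blocked naphthol is not expected to couple oxidatively.

Step 10
Reactants: 15 6-(benzyloxy)-4-(3,4-dimethoxyphenyl)-3-hydroxy-5-methoxynaphthalene-2-carbaldehyde
Product: 16 vitrofolal B, 4-(3,4-dimethoxyphenyl)-3,6-dihydroxy-5-methoxynaphthalene-2-carbaldehyde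
Conditions: BCl3, C6HMe5, CH2Cl2, −78 °C; aqueous work-up
Reagents that add atoms: none
Why: Lewis-acid debenzylation with BCl3 and pentamethylbenzene as a non-basic benzyl-cation scavenger; at −78 °C the three methyl ethers (none ortho to a carbonyl group) and the aldehyde should survive, and the scavenger prevents C-benzylation of the electron-rich rings.

**Compound list**

1 | 2-methoxybenzene-1,3-diol | COc1c(O)cccc1O | starting material
2 | N-[(2,4-dihydroxy-3-methoxyphenyl)methylidene]-N-methylmethanaminium chloride | C[N+](C)=Cc1ccc(O)c(OC)c1O.[Cl-] | intermediate (not isolated)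
3 | 2,4-dihydroxy-3-methoxybenzaldehyde | O=Cc1ccc(O)c(OC)c1O | intermediate
4 | 4-(benzyloxy)-2-hydroxy-3-methoxybenzaldehyde | O=Cc1ccc(OCc2ccccc2)c(OC)c1O | intermediate
5 | 3-(benzyloxy)-6-formyl-2-methoxyphenyl trifluoromethanesulfonate | O=Cc1ccc(OCc2ccccc2)c(OC)c1OS(=O)(=O)C(F)(F)F | intermediate
6 | trimethyl phosphonoacetate | COC(=O)CP(=O)(OC)OC | starting material
7 | methyl (E)-3-[4-(benzyloxy)-3-methoxy-2-{[(trifluoromethyl)sulfonyl]oxy}phenyl]prop-2-enoate | COC(=O)/C=C/c1ccc(OCc2ccccc2)c(OC)c1OS(=O)(=O)C(F)(F)F | intermediate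
8 | 1-(3,4-dimethoxyphenyl)ethanone | CC(=O)c1ccc(OC)c(OC)c1 | starting material
9 | methyl (E)-3-{4-(benzyloxy)-2-[2-(3,4-dimethoxyphenyl)-2-oxoethyl]-3-methoxyphenyl}prop-2-enoate | COC(=O)/C=C/c1ccc(OCc2ccccc2)c(OC)c1CC(=O)c1ccc(OC)c(OC)c1 | intermediate
10 | methyl (E)-3-{4-(benzyloxy)-2-[1-diazo-2-(3,4-dimethoxyphenyl)-2-oxoethyl]-3-methoxyphenyl}prop-2-enoate | COC(=O)/C=C/c1ccc(OCc2ccccc2)c(OC)c1C(=[N+]=[N-])C(=O)c1ccc(OC)c(OC)c1 | intermediate
11 | methyl (E)-3-{4-(benzyloxy)-2-[1-(3,4-dimethoxyphenyl)-2-oxoethenyl]-3-methoxyphenyl}prop-2-enoate (diarylketene) | COC(=O)/C=C/c1ccc(OCc2ccccc2)c(OC)c1C(=C=O)c1ccc(OC)c(OC)c1 | intermediate (not isolated)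
12 | methyl 6-(benzyloxy)-4-(3,4-dimethoxyphenyl)-5-methoxy-3-oxo-2,3-dihydronaphthalene-2-carboxylate (racemic at C2) | COC(=O)C1C=C2C=CC(OCc3ccccc3)=C(OC)C2=C(c2ccc(OC)c(OC)c2)C1=O | intermediate (not isolated)
13 | methyl 6-(benzyloxy)-4-(3,4-dimethoxyphenyl)-3-hydroxy-5-methoxynaphthalene-2-carboxylate | COC(=O)c1cc2ccc(OCc3ccccc3)c(OC)c2c(-c2ccc(OC)c(OC)c2)c1O | intermediate
14 | 7-(benzyloxy)-1-(3,4-dimethoxyphenyl)-3-(hydroxymethyl)-8-methoxynaphthalen-2-ol | OCc1cc2ccc(OCc3ccccc3)c(OC)c2c(-c2ccc(OC)c(OC)c2)c1O | intermediate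
15 | 6-(benzyloxy)-4-(3,4-dimethoxyphenyl)-3-hydroxy-5-methoxynaphthalene-2-carbaldehyde | O=Cc1cc2ccc(OCc3ccccc3)c(OC)c2c(-c2ccc(OC)c(OC)c2)c1O | intermediate
16 | vitrofolal B, 4-(3,4-dimethoxyphenyl)-3,6-dihydroxy-5-methoxynaphthalene-2-carbaldehyde | COc1ccc(-c2c(O)c(C=O)cc3ccc(O)c(OC)c23)cc1OC | target

**Count and risk**

Total step count: 10. Longest linear sequence: 10 steps (1 to 16); 6 and 8 are bought.

Steps most likely to fail:

Step 7. The diazo group or the carbene may be consumed by the neighbouring acrylate (dipolar addition, 1,7-cyclisation) or by insertion into the ortho-methoxy group before the aryl shift, or the ketene may be captured before the dearomatising ring closure. The fallback sets out from 9 and returns at 13, and uses neither a diazo compound nor a ketene. Treating 9 with PhI(OAc)2 and HC(OMe)3 in MeOH with catalytic H2SO4 should move the 3,4-dimethoxyphenyl group from the carbonyl carbon to the benzylic carbon in an ionic oxidative 1,2-aryl shift. This gives methyl (E)-3-{4-(benzyloxy)-2-[1-(3,4-dimethoxyphenyl)-2-methoxy-2-oxoethyl]-3-methoxyphenyl}prop-2-enoate F1. Conjugate reduction of the cinnamate with Mg in MeOH would give methyl 3-{4-(benzyloxy)-2-[1-(3,4-dimethoxyphenyl)-2-methoxy-2-oxoethyl]-3-methoxyphenyl}propanoate F2. Dieckmann condensation (NaH, THF) then closes C2–C3 to methyl 6-(benzyloxy)-4-(3,4-dimethoxyphenyl)-5-methoxy-3-oxo-1,2,3,4-tetrahydronaphthalene-2-carboxylate F3; the other Dieckmann mode leads to a non-enolisable keto ester and reverts. Dehydrogenation with DDQ in dioxane at 80 °C gives 13.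

Step 5. Oxidative addition and reductive elimination at the doubly ortho-substituted triflate may be slow, the base may cleave the triflate at sulfur, or the ketone enolate may add to the cinnamate. The fallback sets out from 7 and returns at 9. Sonogashira coupling of 7 with commercial 4-ethynyl-1,2-dimethoxybenzene (PdCl2(PPh3)2, CuI, Et3N, DMF, 70 °C) should give methyl (E)-3-{4-(benzyloxy)-2-[(3,4-dimethoxyphenyl)ethynyl]-3-methoxyphenyl}prop-2-enoate F4. Hydration catalysed by Ph3PAuNTf2 in aqueous 1,4-dioxane then places the oxygen on the alkyne carbon next to ring C, where the para-methoxy group stabilises positive charge and ring A is twisted out of conjugation. This gives 9.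

Step 6. Diazo transfer to the twisted, hindered enolate may be sluggish, the enolate oxygen may close reversibly onto the acrylate, or the diazo ketone may decompose during isolation. The fallback sets out from 9 and returns at ketene 11, which goes on to 13 as in step 7. Oxidation of 9 with SeO2 in aqueous dioxane at reflux should give methyl (E)-3-{4-(benzyloxy)-2-[2-(3,4-dimethoxyphenyl)-2-oxoacetyl]-3-methoxyphenyl}prop-2-enoate F5. Condensation with TsNHNH2 in MeOH is expected at the unhindered carbonyl next to ring C and gives methyl (E)-3-{4-(benzyloxy)-2-[2-(3,4-dimethoxyphenyl)-2-(2-tosylhydrazinylidene)acetyl]-3-methoxyphenyl}prop-2-enoate F6. Et3N in CH2Cl2 then eliminates sulfinate (Bamford–Stevens type) to the regioisomeric diazo ketone methyl (E)-3-{4-(benzyloxy)-2-[2-diazo-2-(3,4-dimethoxyphenyl)acetyl]-3-methoxyphenyl}prop-2-enoate F7. Its diazo carbon is unhindered and remote from the acrylate. Irradiation as in step 7 makes ring A migrate instead of ring C, so C1–C8a is the bond formed by the shift, and the same ketene 11 results.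

**Further compounds**

F1 | step 7 | methyl (E)-3-{4-(benzyloxy)-2-[1-(3,4-dimethoxyphenyl)-2-methoxy-2-oxoethyl]-3-methoxyphenyl}prop-2-enoate (racemic) | COC(=O)/C=C/c1ccc(OCc2ccccc2)c(OC)c1C(C(=O)OC)c1ccc(OC)c(OC)c1
F2 | step 7 | methyl 3-{4-(benzyloxy)-2-[1-(3,4-dimethoxyphenyl)-2-methoxy-2-oxoethyl]-3-methoxyphenyl}propanoate (racemic) | COC(=O)CCc1ccc(OCc2ccccc2)c(OC)c1C(C(=O)OC)c1ccc(OC)c(OC)c1
F3 | step 7 | methyl 6-(benzyloxy)-4-(3,4-dimethoxyphenyl)-5-methoxy-3-oxo-1,2,3,4-tetrahydronaphthalene-2-carboxylate (mixture of stereoisomers) | COC(=O)C1Cc2ccc(OCc3ccccc3)c(OC)c2C(c2ccc(OC)c(OC)c2)C1=O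
F4 | step 5 | methyl (E)-3-{4-(benzyloxy)-2-[(3,4-dimethoxyphenyl)ethynyl]-3-methoxyphenyl}prop-2-enoate | COC(=O)/C=C/c1ccc(OCc2ccccc2)c(OC)c1C#Cc1ccc(OC)c(OC)c1
F5 | step 6 | methyl (E)-3-{4-(benzyloxy)-2-[2-(3,4-dimethoxyphenyl)-2-oxoacetyl]-3-methoxyphenyl}prop-2-enoate | COC(=O)/C=C/c1ccc(OCc2ccccc2)c(OC)c1C(=O)C(=O)c1ccc(OC)c(OC)c1
F6 | step 6 | methyl (E)-3-{4-(benzyloxy)-2-[2-(3,4-dimethoxyphenyl)-2-(2-tosylhydrazinylidene)acetyl]-3-methoxyphenyl}prop-2-enoate (C=N geometry not defined) | COC(=O)/C=C/c1ccc(OCc2ccccc2)c(OC)c1C(=O)C(=NNS(=O)(=O)c1ccc(C)cc1)c1ccc(OC)c(OC)c1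
F7 | step 6 | methyl (E)-3-{4-(benzyloxy)-2-[2-diazo-2-(3,4-dimethoxyphenyl)acetyl]-3-methoxyphenyl}prop-2-enoate | COC(=O)/C=C/c1ccc(OCc2ccccc2)c(OC)c1C(=O)C(=[N+]=[N-])c1ccc(OC)c(OC)c1
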